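**Plan**

1. Cuts: (i) the three O‑benzyl bonds. (ii) The diol C9‑C8‑C8'‑C9' is folded back into a 5‑menthyloxy‑γ‑butyrolactone. (iii) This lactone is cut in one operation at C7‑C8 (CH2 of the free guaiacyl ring to chain CH) and at C8'‑C7' (chain CH to the CH2 on C5 of the dihydrobenzofuran). (iv) The dihydrobenzofuran is cut at C2‑C3 and at C3‑C3a.
2. Enabling feature: C7 sits on the guaiacyl ring and is the carbonyl carbon of vanillin. C8, flanked by the oxygenated carbons C9 and C9', is the β‑carbon of a butenolide. Both are acceptor carbons, so C7 is reversed in polarity as a lithiated bis(phenylthio)acetal.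
3. Forward: 5‑iodovanillin is O‑alkylated with the second guaiacyl unit, coupled with ethyl diazoacetate and closed to the dihydrobenzofuran, the only ring that has to be built. It is then taken on to the 5‑bromomethyl compound.
4. One flask then joins the vanillin dithioacetal anion, (5R)‑menthyloxybutenolide and the bromide, forming C7‑C8 first and C8'‑C7' second.
5. Stereochemistry: C2 comes from the chiral dirhodium catalyst and C3 from equilibration to the trans ester. C8 is set by addition anti to the menthyloxy group on the acetal carbon, and C8' by alkylation anti to the new C8 substituent.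
6. The helpers leave at the end: the SPh groups with tin hydride, the lactone ring and menthol with LiAlH4, and the benzyl groups by hydrogenolysis.

Key step: step 12

Assumption: the 2S sense of induction of Rh2(R‑PTTL)4 in step 5 is assigned by analogy with related aryldiazoacetate insertions, and the antipodal catalyst is equally available should the sense prove opposite.

**Step 1**
Reactants: 1 5‑iodovanillin (4‑hydroxy‑3‑iodo‑5‑methoxybenzaldehyde); 2 4‑(benzyloxy)‑3‑methoxybenzyl alcohol
Product: 3 4‑{[4‑(benzyloxy)‑3‑methoxybenzyl]oxy}‑3‑iodo‑5‑methoxybenzaldehyde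
Conditions: PPh3, DIAD, THF, 0 °C to rt
Reagents that add atoms: none
Why: Mitsunobu etherification, in which the acidic phenol of 1 (para‑formyl, ortho‑iodo) is alkylated by the activated primary benzylic alcohol under neutral conditions, so no labile electron‑rich benzyl halide has to be handled.

**Step 2**
Reactants: 3 aryl ether aldehyde
Product: 4 (4‑{[4‑(benzyloxy)‑3‑methoxybenzyl]oxy}‑3‑iodo‑5‑methoxyphenyl)methanol
Conditions: NaBH4, MeOH–THF, 0 °C
Reagents that add atoms: none
Why: Borohydride reduction of an aryl aldehyde, which leaves iodide and ethers untouched and removes the para acceptor that could intercept the carbenoid of step 5 and favour ring opening in step 6.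

**Step 3**
Reactants: 4 benzylic alcohol
Product: 5 tert‑butyldimethylsilyl ether of 4
Conditions: TBSCl, imidazole, DMF, rt
Reagents that add atoms: tert‑butyldimethylsilyl chloride CC(C)(C)[Si](C)(C)Cl
Why: Standard silylation of a primary alcohol, which blocks O–H insertion in step 5 and keeps this oxygen distinct from the alcohol released in step 7.

**Step 4**
Reactants: 5 aryl iodide; 6 ethyl diazoacetate
Product: 7 ethyl 2‑diazo‑2‑(2‑{[4‑(benzyloxy)‑3‑methoxybenzyl]oxy}‑5‑{[(tert‑butyldimethylsilyl)oxy]methyl}‑3‑methoxyphenyl)acetate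
Conditions: Pd(PPh3)4 (cat.), Ag2CO3 (0.5 equiv), Et3N, toluene, rt
Reagents that add atoms: none
Why: Palladium‑catalysed cross‑coupling of an aryl iodide with the C–H bond of a diazoacetate with retention of the diazo group, where silver carbonate takes up iodide and the proton so that the aryldiazoacetate arises in one step.

**Step 5**
Reactants: 7 aryldiazoacetate
Product: 8 ethyl (2S,3R)‑cis‑2‑[4‑(benzyloxy)‑3‑methoxyphenyl]‑5‑{[(tert‑butyldimethylsilyl)oxy]methyl}‑7‑methoxy‑2,3‑dihydrobenzofuran‑3‑carboxylate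
Conditions: Rh2(R‑PTTL)4 (1 mol %), toluene, –60 °C
Reagents that add atoms: none
Why: Enantioselective intramolecular 1,5 C–H insertion of a donor/acceptor rhodium carbenoid into the ArCH2–O methylene closes the five‑membered ring at C2–C3, with the chiral carboxylate pocket choosing one of the two enantiotopic benzylic hydrogens (C2 = S) and the cis ester expected as the kinetic product.

**Step 6**
Reactants: 8 cis ester
Product: 9 ethyl (2S,3S)‑trans‑2‑[4‑(benzyloxy)‑3‑methoxyphenyl]‑5‑{[(tert‑butyldimethylsilyl)oxy]methyl}‑7‑methoxy‑2,3‑dihydrobenzofuran‑3‑carboxylate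
Conditions: NaOEt (cat.), EtOH–THF, rt
Reagents that add atoms: none
Why: Base‑mediated epimerisation through the ester enolate places the C3 ester trans to the C2 aryl group under thermodynamic control, while C2 is retained because expulsion of the phenoxide would be the reverse of a disfavoured 5‑endo‑trig closure.

**Step 7**
Reactants: 9 trans ester
Product: 10 [(2S,3R)‑2‑[4‑(benzyloxy)‑3‑methoxyphenyl]‑5‑{[(tert‑butyldimethylsilyl)oxy]methyl}‑7‑methoxy‑2,3‑dihydrobenzofuran‑3‑yl]methanol
Conditions: LiAlH4, THF, 0 °C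
Reagents that add atoms: none
Why: Hydride reduction of the ester to the primary alcohol removes the acidic C3–H/ester combination before any strong base is used and tolerates silyl and benzyl ethers.

**Step 8**
Reactants: 10 primary alcohol
Product: 11 (2S,3R)‑2‑[4‑(benzyloxy)‑3‑methoxyphenyl]‑3‑[(benzyloxy)methyl]‑5‑{[(tert‑butyldimethylsilyl)oxy]methyl}‑7‑methoxy‑2,3‑dihydrobenzofuran
Conditions: NaH, BnBr, Bu4NI (cat.), THF–DMF, 0 °C to rt
Reagents that add atoms: benzyl bromide BrCc1ccccc1
Why: Williamson etherification gives a base‑stable group without acidic hydrogens that leaves together with the two phenolic benzyl groups in the last step.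

**Step 9**
Reactants: 11 silyl ether
Product: 12 (2S,3R)‑2‑[4‑(benzyloxy)‑3‑methoxyphenyl]‑3‑[(benzyloxy)methyl]‑5‑(bromomethyl)‑7‑methoxy‑2,3‑dihydrobenzofuran
Conditions: Ph3PBr2, CH2Cl2, 0 °C to rt; used at once
Reagents that add atoms: triphenylphosphine dibromide BrP(Br)(c1ccccc1)(c1ccccc1)c1ccccc1
Why: Direct conversion of a silyl ether into a bromide with a dibromophosphorane (an Appel‑type alkoxyphosphonium displacement), fastest at the unhindered electron‑rich benzylic position and neutral enough for the benzyl ethers and the ring.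

**Step 10**
Reactants: 13 4‑(benzyloxy)‑3‑methoxybenzaldehyde (O‑benzylvanillin)
Product: 14 1‑(benzyloxy)‑4‑[bis(phenylthio)methyl]‑2‑methoxybenzene
Conditions: PhSH (2.1 equiv), BF3·OEt2 (cat.), CH2Cl2, 0 °C
Reagents that add atoms: thiophenol Sc1ccccc1
Why: Lewis acid catalysed dithioacetalisation of an aryl aldehyde installs the two sulfur groups that will acidify C7–H and stabilise the carbanion.

**Step 11**
Reactants: 15 5‑hydroxyfuran‑2(5H)‑one; 16 (–)‑menthol
Product: 17 (5R)‑5‑[(1R,2S,5R)‑menthyloxy]furan‑2(5H)‑one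
Conditions: neat, 100 °C; crystallisation from petroleum ether, mother liquor re‑equilibrated with CSA (cat.)
Reagents that add atoms: none
Why: Acetalisation of the pseudo‑acid with the chiral alcohol gives two C5 epimers that interconvert under acid, and the 5R epimer is collected by crystallisation (crystallisation‑driven epimer enrichment).

**Step 12**
Reactants: 14 vanillin bis(phenylthio)acetal; 17 (5R)‑menthyloxybutenolide; 12 benzylic bromide
Product: 20 (3R,4R,5R)‑3‑{[(2S,3R)‑2‑(4‑benzyloxy‑3‑methoxyphenyl)‑3‑(benzyloxymethyl)‑7‑methoxy‑2,3‑dihydrobenzofuran‑5‑yl]methyl}‑4‑[(4‑benzyloxy‑3‑methoxyphenyl)bis(phenylthio)methyl]‑5‑[(1R,2S,5R)‑menthyloxy]dihydrofuran‑2(3H)‑one, via lithiated dithioacetal 18 (not isolated), via lithium lactone enolate 19 (not isolated)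
Conditions: n‑BuLi, THF, –78 °C; then 17, –78 °C; then 12, DMPU, –78 °C to rt
Reagents that add atoms: none
Why: n‑BuLi removes the C7–H of 14, so that in 18 the former aldehyde carbon of vanillin is a nucleophile, 18 adds 1,4 to the butenolide to form C7–C8, and the resulting enolate 19 is alkylated in the same flask at C8' by bromide 12 in an SN2 step. The closest known reaction type is the tandem conjugate addition–enolate alkylation of lithiated aryl bis(phenylthio)acetals on 5‑alkoxyfuran‑2(5H)‑ones, which is established for dibenzylbutyrolactone and dibenzylbutanediol lignans. No ring is closed, since the lactone of 17 is a temporary ring that only carries stereochemical information. C8 (lactone C4) is set because the carbanion approaches the face anti to the C5 menthyloxy group, and C8' (lactone C3) is set because the bromide approaches anti to the very large C(SPh)2Ar group, which should give the trans,trans 3R,4R,5R array. The step needs 1,4 over 1,2 addition, secured by the soft sulfur‑stabilised carbanion, and it needs alkylation to outrun proton transfer, secured because 12 carries C9'' as a benzyl ether at the alcohol level and so has no acidic C–H or O–H. The C2 and C3 centres of the dihydrobenzofuran take no part in the step.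

**Step 13**
Reactants: 20 dithioacetal lactone
Product: 21 (3R,4R,5R)‑4‑(4‑benzyloxy‑3‑methoxybenzyl)‑3‑{[(2S,3R)‑2‑(4‑benzyloxy‑3‑methoxyphenyl)‑3‑(benzyloxymethyl)‑7‑methoxy‑2,3‑dihydrobenzofuran‑5‑yl]methyl}‑5‑[(1R,2S,5R)‑menthyloxy]dihydrofuran‑2(3H)‑one
Conditions: Bu3SnH (excess), AIBN (portions), toluene, reflux
Reagents that add atoms: none
Why: Radical desulfurisation with tin hydride cleaves both benzylic C–S bonds through stabilised benzylic radicals and leaves benzyl ethers, the benzylic C2–O bond and the lactone acetal untouched.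

**Step 14**
Reactants: 21 menthyloxy lactone
Product: 22 (2R,3R)‑2‑(4‑benzyloxy‑3‑methoxybenzyl)‑3‑{[(2S,3R)‑2‑(4‑benzyloxy‑3‑methoxyphenyl)‑3‑(benzyloxymethyl)‑7‑methoxy‑2,3‑dihydrobenzofuran‑5‑yl]methyl}butane‑1,4‑diol
Conditions: LiAlH4, THF, 0 °C to rt
Reagents that add atoms: none
Why: Hydride reduction of the lactone opens the ring to a hemiacetal alkoxide that expels menthoxide and is reduced further, so C9 and C9' both end as CH2OH faster than the transient aldehydes can enolise at C8 or C8'.

**Step 15**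
Reactants: 22 tribenzyl ether
Product: 23 target, (2R,3R)‑2‑(4‑hydroxy‑3‑methoxybenzyl)‑3‑{[(2S,3R)‑2‑(4‑hydroxy‑3‑methoxyphenyl)‑3‑(hydroxymethyl)‑7‑methoxy‑2,3‑dihydrobenzofuran‑5‑yl]methyl}butane‑1,4‑diol
Conditions: H2 (1 atm), 10 % Pd/C, EtOAc–MeOH, rt
Reagents that add atoms: none
Why: Catalytic hydrogenolysis removes the three unhindered primary benzyl ethers, while the secondary, ring‑bound and hindered C2–O bond of 2‑aryl‑2,3‑dihydrobenzofurans is known to tolerate these mild neutral conditions.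

**Compound list**

1 | 5‑iodovanillin | COc1cc(C=O)cc(I)c1O | starting material
2 | 4‑(benzyloxy)‑3‑methoxybenzyl alcohol | COc1cc(CO)ccc1OCc1ccccc1 | starting material
3 | 4‑{[4‑(benzyloxy)‑3‑methoxybenzyl]oxy}‑3‑iodo‑5‑methoxybenzaldehyde | COc1cc(C=O)cc(I)c1OCc1ccc(OCc2ccccc2)c(OC)c1 | intermediate
4 | (4‑{[4‑(benzyloxy)‑3‑methoxybenzyl]oxy}‑3‑iodo‑5‑methoxyphenyl)methanol | COc1cc(CO)cc(I)c1OCc1ccc(OCc2ccccc2)c(OC)c1 | intermediate
5 | TBS ether of 4 | COc1cc(CO[Si](C)(C)C(C)(C)C)cc(I)c1OCc1ccc(OCc2ccccc2)c(OC)c1 | intermediate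
6 | ethyl diazoacetate | CCOC(=O)C=[N+]=[N-] | starting material
7 | ethyl aryldiazoacetate | CCOC(=O)C(=[N+]=[N-])c1cc(CO[Si](C)(C)C(C)(C)C)cc(OC)c1OCc1ccc(OCc2ccccc2)c(OC)c1 | intermediate
8 | (2S,3R)‑cis dihydrobenzofuran ethyl ester | CC(C)(C)[Si](C)(C)OCc1cc(OC)c2c(c1)[C@@H](C(=O)OCC)[C@@H](c1ccc(OCc3ccccc3)c(OC)c1)O2 | intermediate
9 | (2S,3S)‑trans dihydrobenzofuran ethyl ester | CC(C)(C)[Si](C)(C)OCc1cc(OC)c2c(c1)[C@H](C(=O)OCC)[C@@H](c1ccc(OCc3ccccc3)c(OC)c1)O2 | intermediate
10 | (2S,3R)‑trans 3‑hydroxymethyl dihydrobenzofuran | CC(C)(C)[Si](C)(C)OCc1cc(OC)c2c(c1)[C@H](CO)[C@@H](c1ccc(OCc3ccccc3)c(OC)c1)O2 | intermediate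
11 | (2S,3R)‑3‑benzyloxymethyl 5‑silyloxymethyl dihydrobenzofuran | CC(C)(C)[Si](C)(C)OCc1cc(OC)c2c(c1)[C@H](COCc1ccccc1)[C@@H](c1ccc(OCc3ccccc3)c(OC)c1)O2 | intermediate
12 | (2S,3R)‑5‑bromomethyl dihydrobenzofuran | BrCc1cc(OC)c2c(c1)[C@H](COCc1ccccc1)[C@@H](c1ccc(OCc3ccccc3)c(OC)c1)O2 | intermediate
13 | 4‑(benzyloxy)‑3‑methoxybenzaldehyde | COc1cc(C=O)ccc1OCc1ccccc1 | starting material
14 | O‑benzylvanillin bis(phenylthio)acetal | COc1cc(C(Sc2ccccc2)Sc2ccccc2)ccc1OCc1ccccc1 | intermediate
15 | 5‑hydroxyfuran‑2(5H)‑one | OC1OC(=O)C=C1 | starting material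
16 | (–)‑menthol, (1R,2S,5R) | CC(C)[C@@H]1CC[C@@H](C)C[C@H]1O | starting material
17 | (5R)‑5‑[(1R,2S,5R)‑menthyloxy]furan‑2(5H)‑one | O=C1C=C[C@H](O[C@@H]2C[C@H](C)CC[C@H]2C(C)C)O1 | intermediate
18 | lithiated dithioacetal | COc1cc(C([Li])(Sc2ccccc2)Sc2ccccc2)ccc1OCc1ccccc1 | intermediate
19 | lithium lactone enolate | [Li]OC1=C[C@@H](C(Sc2ccccc2)(Sc2ccccc2)c2ccc(OCc3ccccc3)c(OC)c2)[C@H](O[C@@H]2C[C@H](C)CC[C@H]2C(C)C)O1 | intermediate
20 | (3R,4R,5R)‑three‑component lactone with C7(SPh)2 | O=C1[C@H](Cc2cc(OC)c3c(c2)[C@H](COCc2ccccc2)[C@@H](c2ccc(OCc4ccccc4)c(OC)c2)O3)[C@@H](C(Sc2ccccc2)(Sc2ccccc2)c2ccc(OCc3ccccc3)c(OC)c2)[C@H](O[C@@H]2C[C@H](C)CC[C@H]2C(C)C)O1 | intermediate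
21 | (3R,4R,5R)‑desulfurised lactone | O=C1[C@H](Cc2cc(OC)c3c(c2)[C@H](COCc2ccccc2)[C@@H](c2ccc(OCc4ccccc4)c(OC)c2)O3)[C@@H](Cc2ccc(OCc3ccccc3)c(OC)c2)[C@H](O[C@@H]2C[C@H](C)CC[C@H]2C(C)C)O1 | intermediate
22 | (2R,3R)‑tribenzyl diol | COc1cc(C[C@@H](CO)[C@H](CO)Cc2cc(OC)c3c(c2)[C@H](COCc2ccccc2)[C@@H](c2ccc(OCc4ccccc4)c(OC)c2)O3)ccc1OCc1ccccc1 | intermediate
23 | target CNP0256425.1 | COc1cc(C[C@@H](CO)[C@H](CO)Cc2cc(OC)c3c(c2)[C@H](CO)[C@@H](c2ccc(O)c(OC)c2)O3)ccc1O | target

**Step count and risks**

Total step count: 15. Longest linear sequence: 13 (steps 1–9 and 12–15).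

**Step 12.** The crowded enolate may be protonated or may decay faster than it is alkylated, so that the third component is not taken up.
- Fallback: the two C–C bonds are made in separate operations, and the second one on an unhindered enolate.
- 18 is added to 17 as before, but the enolate is quenched with NH4Cl to give the (4R,5R) Michael adduct F1.
- Bu3SnH/AIBN removes both phenylthio groups to give the (4R,5R)‑4‑benzyl‑5‑menthyloxy lactone F2.
- LiHMDS in THF at –78 °C converts F2 into its lithium enolate F3, which is alkylated with 12 anti to the C4 benzyl group.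
- This sets out from 14, 17 and 12 and comes back to the route at 21.

**Step 5.** The catalyst pocket may distinguish the two enantiotopic benzylic hydrogens poorly, or carbene dimerisation may compete.
- Fallback: a covalent auxiliary and separation of diastereomers replace pure catalyst control.
- The menthol enantiomer (F9) that furnishes the 2S dihydrobenzofuran is converted with glyoxylic acid chloride tosylhydrazone and Et3N into menthyl diazoacetate F4.
- F4 is coupled with 5 under palladium/silver catalysis to the menthyl aryldiazoacetate F5.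
- Rhodium‑catalysed insertion gives the cis‑(2S,3R) menthyl ester F6, and DBU equilibrates it to the trans‑(2S,3S) menthyl ester F7.
- F7 is brought to diastereomeric purity by crystallisation or chromatography and reduced with LiAlH4.
- This sets out from 5 and F9 and comes back to the route at 10.

**Step 4.** Oxidative addition at the ortho‑alkoxy iodide may be slower than loss of nitrogen from the palladium‑bound diazo ester.
- Fallback: the arylacetate is built first and the diazo group is introduced afterwards.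
- 5 is coupled with the Reformatsky reagent BrZnCH2CO2Et (Pd(dba)2, bulky phosphine, THF) to the ethyl arylacetate F8.
- A Regitz diazo transfer (p‑ABSA, DBU, MeCN) converts F8 into the diazo ester.
- This sets out from 5 and comes back to the route at 7.

**Further compounds**

F1 | step 12 | (4R,5R)‑4‑[(4‑benzyloxy‑3‑methoxyphenyl)bis(phenylthio)methyl]‑5‑[(1R,2S,5R)‑menthyloxy]dihydrofuran‑2(3H)‑one | O=C1C[C@@H](C(Sc2ccccc2)(Sc2ccccc2)c2ccc(OCc3ccccc3)c(OC)c2)[C@H](O[C@@H]2C[C@H](C)CC[C@H]2C(C)C)O1
F2 | step 12 | (4R,5R)‑4‑(4‑benzyloxy‑3‑methoxybenzyl)‑5‑[(1R,2S,5R)‑menthyloxy]dihydrofuran‑2(3H)‑one | O=C1C[C@@H](Cc2ccc(OCc3ccccc3)c(OC)c2)[C@H](O[C@@H]2C[C@H](C)CC[C@H]2C(C)C)O1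
F3 | step 12 | lithium enolate of F2 | [Li]OC1=C[C@@H](Cc2ccc(OCc3ccccc3)c(OC)c2)[C@H](O[C@@H]2C[C@H](C)CC[C@H]2C(C)C)O1
F4 | step 5 | menthyl diazoacetate | CC(C)C1CCC(C)CC1OC(=O)C=[N+]=[N-]
F5 | step 5 | menthyl aryldiazoacetate | CC(C)C1CCC(C)CC1OC(=O)C(=[N+]=[N-])c1cc(CO[Si](C)(C)C(C)(C)C)cc(OC)c1OCc1ccc(OCc2ccccc2)c(OC)c1
F6 | step 5 | cis‑(2S,3R) dihydrobenzofuran menthyl ester | CC(C)(C)[Si](C)(C)OCc1cc(OC)c2c(c1)[C@@H](C(=O)OC1CC(C)CCC1C(C)C)[C@@H](c1ccc(OCc3ccccc3)c(OC)c1)O2
F7 | step 5 | trans‑(2S,3S) dihydrobenzofuran menthyl ester | CC(C)(C)[Si](C)(C)OCc1cc(OC)c2c(c1)[C@H](C(=O)OC1CC(C)CCC1C(C)C)[C@@H](c1ccc(OCc3ccccc3)c(OC)c1)O2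
F8 | step 4 | ethyl 2‑(2‑{[4‑(benzyloxy)‑3‑methoxybenzyl]oxy}‑5‑{[(tert‑butyldimethylsilyl)oxy]methyl}‑3‑methoxyphenyl)acetate | CCOC(=O)Cc1cc(CO[Si](C)(C)C(C)(C)C)cc(OC)c1OCc1ccc(OCc2ccccc2)c(OC)c1
F9 | step 5 | menthol (one enantiomer; hand of the menthyl group not drawn here or in F4–F7) | CC(C)C1CCC(C)CC1O
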